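The runs are calculated for substances that don't exist.

- Amounts say more here than percentages: Sunday's target readings average 36.2% of 0.20 M starting material, which reads as 0.0724 M of target.

| setting | Saturday's | Sunday's | Tuesday's | blue | violet |
|---|---|---|---|---|---|
| starting material | 0.20 M | 0.20 M | 0.14 M | 0.20 M | 0.060 M |
| reagent | 0.19 M | 0.19 M | 0.19 M | 0.190 M | 0.190 M |
| free catalyst | 0.77 mM | 1.3 mM | 1 mM | 1.0 mM | 1.5 mM |
| temperature | 55 °C | 70 °C | 55 °C | 70 °C | 70 °C |
| remark | run made earlier | run made earlier | run made earlier |  |  |
| time |  |  |  | 40 h | 40 h |

| run | time / h | target / % | starting material / % |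
|---|---|---|---|
| Saturday's | 3.00 | 5.4 | 35.9 |
| Saturday's | 8.00 | 10.5 | 15.1 |
| Saturday's | 15.0 | 20.4 | 2.4 |
| Saturday's | 25.0 | 22.3 | 0.8 |
| Saturday's | 30.0 | 22.5 | 0 |
| Saturday's | 40.0 | 22.6 | 0.5 |
| Saturday's | 60.0 | 23.5 | 0 |
| Sunday's | 4.00 | 37.1 | 0.7 |
| Sunday's | 8.00 | 36.2 | 0 |
| Sunday's | 12.0 | 35.6 | 1.1 |
| Sunday's | 15.0 | 35.2 | 0 |
| Sunday's | 20.0 | 37.0 | 0.2 |
| Sunday's | 25.0 | 36.3 | 0 |
| Sunday's | 30.0 | 36.1 | 0 |
| Tuesday's | 12.0 | 31.5 | 2.0 |
| Tuesday's | 25.0 | 35.4 | 0 |
| Tuesday's | 30.0 | 36.5 | 0 |
| Tuesday's | 48.0 | 34.8 | 0 |
| Tuesday's | 60.0 | 34.6 | 0.5 |

(readings scatter by 1 percentage point)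

- the numbers in the tables scatter by 1 percentage point (one standard deviation)

- the flask that ends with the higher amount of target, in percent of the starting material charged, or "neither" when 2 percentage points or less lies between them (blue / violet / neither)
- final target, as a percentage of the starting material charged, in blue
- final target, as a percentage of the starting material charged, in violet

- In Saturday's run, starting material falls from 35.9% to 2.4% between 3.00 h and 15.0 h. Yet target reads faster in the later stretch, gaining 9.9 percentage points in 7.00 h against 5.1 points in 5.00 h.
- So I read the catalyst as working at a steady pace set by its amount (zero order in starting material), and I assume a loss that goes with the square of starting material.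
- On these two assumed paces, they cross at a level of starting material that grows with the square root of the catalyst. Above that level I expect the loss to win, so at one temperature and one amount of catalyst I take a heavily charged flask to end near one amount of target: the target ceiling, the plateau concentration of target, which I scale with the square root of the catalyst.
- As a check at 55 °C, Saturday's late readings average 0.0457 M of target, which scales to 37.2% for Tuesday's run, whose late readings average 35.3%.
- At 70 °C, blue's ceiling over its charge gives 31.8%. Violet's ceiling of 0.0778 M stands above its 0.060 M charge, so the ceiling gives me no percentage for violet.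
- Turned round, on the same two assumed paces and with both flasks at 70 °C, I reckon violet's percentage could fall to blue's if violet's starting material squared over catalyst reached blue's, but it stands 16.7 times below. I say violet.
- The forecast also says violet, with 30% (27% to 33%) for blue and 65% (55% to 78%) for violet, on this ground: “The plateau follows the catalyst-to-substrate ratio.” My scaling differs, using the square of the charge.

- Blue ends at 32.1% and violet at 77.7%.

    starting material + free catalyst → catalyst intermediate A (k = 8300 /M/h, Ea = 36.0 kJ/mol)
    reagent + catalyst intermediate A → catalyst intermediate B (k = 6500 /M/h, Ea = 51.0 kJ/mol)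
    catalyst intermediate B → free catalyst + target (k = 19.0 /h, Ea = 101 kJ/mol)
    target → over-reaction product (k = 3.20 × 10⁻⁴ /h, Ea = 117 kJ/mol)
    2 starting material → homo dimer (k = 3.90 /M/h, Ea = 63.0 kJ/mol)
    (constants at 70 °C)

- Homo dimer holds 67.5% of blue's starting material and 21.3% of violet's at 40.0 h. A further flask, like violet but charged with 0.15 M of starting material, tests the ceiling again: violet's ceiling over that charge gives 51.9%, and the target of this further flask ends at 47.1%.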